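**Plan**

1. Retrosynthesis: both interflavan C4–C8 bonds are cut (Friedel–Crafts), first middle→lower, then upper→middle. The upper unit comes from (−)-epicatechin, the lower from (+)-catechin, and the 5-deoxy middle unit is built de novo.
2. The pyran ring C of the middle unit (O1, C2, C3, C4, C4a, C8a) is traced back, by pulling C4 out of the ring, to the five-membered ring of a 2-aryl-3-methylidene-2,3-dihydrobenzofuran (O1, C2, C3, C3a, C7a; C4 is the exocyclic CH2).
3. Enabling feature: in ring A of the middle unit O7 is para and O1 ortho to C4a, so C4a is an excellent migrating aryl carbon. It shifts from C3 to the exocyclic CH2 under an aryl-iodane oxidant and the ring grows by one carbon to the flavan-3-one.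
4. Forward: 4-iodoresorcinol + 3,4-bis(benzyloxy)benzaldehyde → aryl propargyl ether → radical 5-exo-dig closure of the furan ring → ring enlargement to ring C → cis-flavan-3-ol → Br block at C6, sulfide at C4 → upper unit onto C8 → lower unit onto C4 → hydrogenolysis.
5. Stereochemistry: C2 and C3 of the middle unit are set together by asymmetric transfer hydrogenation with dynamic kinetic resolution of the C2-labile 3-ketone. Both new C4 centres arise by attack anti to the axial 3-OH of a 2,3-cis unit (3,4-trans). The other four centres come from the natural flavan-3-ols.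
6. Helpers: silyl ether on O7, Br at C6 (middle) and C8 (upper) as blocking groups, a 2,6-dimethylphenyl sulfide at C4 as a leaving group inert in the first coupling. Benzyl ethers and both bromines leave in the last step.

Key step: step 5

Remark: the four compounds from the propargylic alcohol to the flavan-3-one are carried as racemates on purpose, since C2 is set only in step 6. Which enantiomer of the ruthenium catalyst (and, in the fallback, which lipase) gives the 2R,3R series is to be settled by a trial run.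

**Route**

Step 1
Reactants: 1 4-iodobenzene-1,3-diol (4-iodoresorcinol)
Product: 2 2-iodo-5-[(triisopropylsilyl)oxy]phenol
Conditions: i-Pr3SiCl (1.0 equiv), imidazole, DMF, 0 °C
Reagents that add atoms: chlorotriisopropylsilane, CC(C)[Si](Cl)(C(C)C)C(C)C
Why: Silyl ether formation: the bulky chlorosilane should react at the unhindered hydroxyl para to iodine and leave the hydroxyl ortho to iodine free for the later ether link to C2.

Step 2
Reactants: 3 3,4-bis(benzyloxy)benzaldehyde
Product: 4 rac-1-[3,4-bis(benzyloxy)phenyl]prop-2-yn-1-ol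
Conditions: HC≡CMgBr, THF, 0 °C; aq. NH4Cl
Reagents that add atoms: ethynylmagnesium bromide, C#C[Mg]Br
Why: Grignard addition of the alkynyl magnesium reagent to the aldehyde gives the propargylic alcohol, left racemic because this carbon (later C2) becomes epimerisable at the ketone stage and is set in step 6.

Step 3
Reactants: 2 2-iodo-5-[(triisopropylsilyl)oxy]phenol, 4 rac-1-[3,4-bis(benzyloxy)phenyl]prop-2-yn-1-ol
Product: 5 rac-[3-({1-[3,4-bis(benzyloxy)phenyl]prop-2-yn-1-yl}oxy)-4-iodophenoxy]triisopropylsilane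
Conditions: PPh3, DIAD, THF, 0 °C to rt
Reagents that add atoms: none
Why: Mitsunobu reaction: the acidic ortho-iodophenol displaces the phosphonium-activated secondary propargylic alcohol and forms the aryl ether bond O1–C2.

Step 4
Reactants: 5 rac-[3-({1-[3,4-bis(benzyloxy)phenyl]prop-2-yn-1-yl}oxy)-4-iodophenoxy]triisopropylsilane
Product: 6 rac-2-[3,4-bis(benzyloxy)phenyl]-3-methylidene-6-[(triisopropylsilyl)oxy]-2,3-dihydrobenzofuran
Conditions: (Me3Si)3SiH (slow addition), AIBN (cat.), toluene, 80 °C; filtration through basic Al2O3, used at once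
Reagents that add atoms: none
Why: Radical 5-exo-dig cyclisation: the silyl radical abstracts iodine, the aryl radical adds to the internal alkyne carbon and the vinyl radical takes hydrogen from the silane, which closes the five-membered ring with an exocyclic methylene under neutral conditions that should not isomerise it to the benzofuran.

Step 5
Reactants: 6 rac-2-[3,4-bis(benzyloxy)phenyl]-3-methylidene-6-[(triisopropylsilyl)oxy]-2,3-dihydrobenzofuran
Product: 9 rac-2-[3,4-bis(benzyloxy)phenyl]-7-[(triisopropylsilyl)oxy]chroman-3-one, via alkyl(phenyl)iodane adduct 7 (not isolated), via dimethyl ketal 8 (not isolated)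
Conditions: PhI(OH)OTs (1.1 equiv), MeOH, −20 to 0 °C; then 1 M HCl, THF, rt
Reagents that add atoms: water, O (supplies the carbonyl oxygen when ketal 8 is hydrolysed); methanol, CO (carried only in 7 and 8)
Why: The electrophilic trivalent iodine of PhI(OH)OTs adds to the exocyclic CH2 of 6 and methanol caps the benzylic C3 (adduct 7); iodobenzene then leaves from the CH2 with a 1,2-shift of the ring-A carbon C3a through a phenonium ion, which places the CH2 between C3 and the arene and turns the five-membered ring (O1, C2, C3, C3a, C7a) into the six-membered pyran ring, the methoxy-stabilised cation at C3 being trapped as ketal 8 and hydrolysed to ketone 9. The closest known reaction type is the oxidative rearrangement of 1,1-disubstituted aryl alkenes and the ring expansion of 1-methylidene benzocycloalkanes to β-benzocycloalkenones with the same reagent. No ring is closed by cyclisation: the ring grows by one carbon through the 1,2-aryl shift (the transient phenonium ion is a spiro three-membered ring that reopens at once). No stereocentre is formed; C2 is not touched, stays racemic and is set together with C3 in step 6. The step needs migration of the aryl carbon and not of C2, and capture of the C3 cation by methanol and not loss of H-2 (aromatisation to a benzofuran); the para-silyloxy and ortho-alkoxy groups make the aryl carbon the best migrating group, and methanol as solvent at low temperature should make capture faster than elimination.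

Step 6
Reactants: 9 rac-2-[3,4-bis(benzyloxy)phenyl]-7-[(triisopropylsilyl)oxy]chroman-3-one
Product: 10 (2R,3R)-2-[3,4-bis(benzyloxy)phenyl]-7-[(triisopropylsilyl)oxy]chroman-3-ol (2,3-cis)
Conditions: RuCl(p-cymene)[(S,S)-TsDPEN] or its (R,R) enantiomer (2 mol%), HCO2H–Et3N (1:2), DMF, 40 °C, Ar
Reagents that add atoms: none
Why: Asymmetric transfer hydrogenation with dynamic kinetic resolution, known for 2-arylcycloalkanones: H-2 of the α-aryl-α-aryloxy ketone exchanges under the amine while the chiral ruthenium hydride reduces one enantiomer from the face anti to the 2-aryl group, which should give the 2,3-cis alcohol and set C2 and C3 together.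

Step 7
Reactants: 10 (2R,3R)-2-[3,4-bis(benzyloxy)phenyl]-7-[(triisopropylsilyl)oxy]chroman-3-ol
Product: 11 (2R,3R)-2-[3,4-bis(benzyloxy)phenyl]chromane-3,7-diol (3',4'-di-O-benzylepifisetinidol)
Conditions: Bu4NF, THF, 0 °C
Reagents that add atoms: none
Why: Fluoride-mediated desilylation frees the 7-OH, which is needed as the activating group ortho to C8 and para to C4a in the following steps.

Step 8
Reactants: 11 (2R,3R)-2-[3,4-bis(benzyloxy)phenyl]chromane-3,7-diol
Product: 12 (2R,3R)-6-bromo-2-[3,4-bis(benzyloxy)phenyl]chromane-3,7-diol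
Conditions: NBS (1.0 equiv), CH2Cl2–THF, −78 °C
Reagents that add atoms: N-bromosuccinimide, O=C1CCC(=O)N1Br
Why: Electrophilic aromatic bromination of the phenol should occur at C6, ortho to 7-OH, para to O1 and less hindered than C8, and installs the blocking group that later steers the upper unit to C8.

Step 9
Reactants: 12 (2R,3R)-6-bromo-2-[3,4-bis(benzyloxy)phenyl]chromane-3,7-diol
Product: 14 (2R,3R,4S)-6-bromo-2-[3,4-bis(benzyloxy)phenyl]-4-(2-ethoxyethoxy)chromane-3,7-diol (3,4-trans), via para-quinone methide 13 (not isolated)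
Conditions: DDQ (1.1 equiv), EtOCH2CH2OH (5 equiv), CH2Cl2, 0 °C
Reagents that add atoms: 2-ethoxyethanol, CCOCCO
Why: DDQ dehydrogenation of a para-alkylphenol (7-OH is para to C4a) gives para-quinone methide 13, and 1,6-addition of the alcohol at C4 anti to the 3-OH restores ring A; C4 is ionised again later, so its configuration is not critical.

Step 10
Reactants: 14 (2R,3R,4S)-6-bromo-2-[3,4-bis(benzyloxy)phenyl]-4-(2-ethoxyethoxy)chromane-3,7-diol
Product: 15 (2R,3S,4S)-6-bromo-2-[3,4-bis(benzyloxy)phenyl]-4-[(2,6-dimethylphenyl)sulfanyl]chromane-3,7-diol (2,3-cis, 3,4-trans)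
Conditions: 2,6-Me2C6H3SH (3 equiv), BF3·OEt2, CH2Cl2, −78 to −30 °C
Reagents that add atoms: 2,6-dimethylbenzenethiol, Cc1cccc(C)c1S
Why: Lewis-acid-mediated thiolysis-type exchange (SN1): BF3 ionises the 4-alkoxy group and the thiol adds to the benzylic cation anti to the 3-OH, giving a hindered aryl sulfide that hard Lewis acids do not activate.

Step 11
Reactants: 16 (−)-epicatechin
Product: 17 5,7,3',4'-tetra-O-benzyl-(−)-epicatechin
Conditions: BnBr, K2CO3, DMF, 0 °C to rt
Reagents that add atoms: benzyl bromide, BrCc1ccccc1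
Why: Williamson ether synthesis: K2CO3 deprotonates only the four phenols, so the secondary 3-OH stays free.

Step 12
Reactants: 17 5,7,3',4'-tetra-O-benzyl-(−)-epicatechin
Product: 18 8-bromo-5,7,3',4'-tetra-O-benzyl-(−)-epicatechin
Conditions: NBS (1.0 equiv), CH2Cl2, −78 °C to rt
Reagents that add atoms: N-bromosuccinimide, O=C1CCC(=O)N1Br
Why: Electrophilic aromatic bromination at C8, the most reactive position of the 5,7-dialkoxy ring A, caps this unit against condensation with itself.

Step 13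
Reactants: 18 8-bromo-5,7,3',4'-tetra-O-benzyl-(−)-epicatechin
Product: 19 8-bromo-4β-(2-ethoxyethoxy)-5,7,3',4'-tetra-O-benzyl-(−)-epicatechin (2R,3R,4S; 3,4-trans)
Conditions: DDQ, EtOCH2CH2OH, CH2Cl2, rt
Reagents that add atoms: 2-ethoxyethanol, CCOCCO
Why: Oxidative benzylic C–H etherification: DDQ abstracts hydride from C4 (cation stabilised by O1, O5 and O7) and the alcohol adds anti to the 3-OH to give the 3,4-trans ether.

Step 14
Reactants: 19 8-bromo-4β-(2-ethoxyethoxy)-5,7,3',4'-tetra-O-benzyl-(−)-epicatechin, 15 (2R,3S,4S)-6-bromo-2-[3,4-bis(benzyloxy)phenyl]-4-[(2,6-dimethylphenyl)sulfanyl]chromane-3,7-diol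
Product: 20 8-bromo-5,7,3',4'-tetra-O-benzylepicatechin-(4β→8)-[6-bromo-3',4'-di-O-benzyl-4β-(2,6-dimethylphenylsulfanyl)epifisetinidol]
Conditions: BF3·OEt2, 4 Å MS, CH2Cl2, −78 to −30 °C; 15 in slight excess
Reagents that add atoms: none
Why: Friedel–Crafts alkylation: BF3 ionises the 4-alkoxy group of 19 and the cation attacks the only free activated position of 15, C8 ortho to the free 7-OH (C6 is blocked by Br, and Br at C8 of 19 stops self-condensation), from the face anti to the axial 3-OH, which should give the 3,4-trans (4β) bond while the shielded sulfide at C4 of 15 stays untouched.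

Step 15
Reactants: 21 (+)-catechin
Product: 22 5,7,3',4'-tetra-O-benzyl-(+)-catechin
Conditions: BnBr, K2CO3, DMF, 0 °C to rt
Reagents that add atoms: benzyl bromide, BrCc1ccccc1
Why: Williamson ether synthesis on the four phenols only, the secondary 3-OH staying free.

Step 16
Reactants: 20 8-bromo-5,7,3',4'-tetra-O-benzylepicatechin-(4β→8)-[6-bromo-3',4'-di-O-benzyl-4β-(2,6-dimethylphenylsulfanyl)epifisetinidol], 22 5,7,3',4'-tetra-O-benzyl-(+)-catechin
Product: 23 8-bromo-5,7,3',4'-tetra-O-benzylepicatechin-(4β→8)-(6-bromo-3',4'-di-O-benzylepifisetinidol)-(4β→8)-5,7,3',4'-tetra-O-benzylcatechin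
Conditions: AgBF4, 22 (3 equiv), THF, 0 °C, dark
Reagents that add atoms: none
Why: Friedel–Crafts alkylation after thiophilic activation: AgBF4 binds sulfur, the C4–S bond ionises with help of the para 7-OH, and C8 of the benzylated catechin attacks the cation anti to the axial 3-OH of the 2,3-cis middle unit, which should set the second 3,4-trans (4β→8) bond.

Step 17
Reactants: 23 8-bromo-5,7,3',4'-tetra-O-benzylepicatechin-(4β→8)-(6-bromo-3',4'-di-O-benzylepifisetinidol)-(4β→8)-5,7,3',4'-tetra-O-benzylcatechin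
Product: 24 epicatechin-(4β→8)-epifisetinidol-(4β→8)-catechin (target)
Conditions: H2 (1 atm), Pd(OH)2/C, Et3N, THF–MeOH–H2O, rt
Reagents that add atoms: none
Why: Catalytic hydrogenolysis cleaves the ten benzyl ethers and both aryl C–Br blocking groups in one operation, Et3N taking up HBr so that the acid-labile interflavan bonds should survive.

**Compound list**

1 | 4-iodobenzene-1,3-diol (4-iodoresorcinol) | Oc1ccc(I)c(O)c1 | starting material
2 | 2-iodo-5-[(triisopropylsilyl)oxy]phenol | Oc1cc(O[Si](C(C)C)(C(C)C)C(C)C)ccc1I | intermediate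
3 | 3,4-bis(benzyloxy)benzaldehyde | O=Cc1ccc(OCc2ccccc2)c(OCc2ccccc2)c1 | starting material
4 | rac-1-[3,4-bis(benzyloxy)phenyl]prop-2-yn-1-ol | C#CC(O)c1ccc(OCc2ccccc2)c(OCc2ccccc2)c1 | intermediate
5 | rac-[3-({1-[3,4-bis(benzyloxy)phenyl]prop-2-yn-1-yl}oxy)-4-iodophenoxy]triisopropylsilane | C#CC(Oc1cc(O[Si](C(C)C)(C(C)C)C(C)C)ccc1I)c1ccc(OCc2ccccc2)c(OCc2ccccc2)c1 | intermediate
6 | rac-2-[3,4-bis(benzyloxy)phenyl]-3-methylidene-6-[(triisopropylsilyl)oxy]-2,3-dihydrobenzofuran | C=C1c2ccc(O[Si](C(C)C)(C(C)C)C(C)C)cc2OC1c1ccc(OCc2ccccc2)c(OCc2ccccc2)c1 | intermediate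
7 | rac-{[2-[3,4-bis(benzyloxy)phenyl]-3-methoxy-6-[(triisopropylsilyl)oxy]-2,3-dihydrobenzofuran-3-yl]methyl}(phenyl)(tosyloxy)-λ3-iodane (formed in the flask) | COC1(CI(c2ccccc2)OS(=O)(=O)c2ccc(C)cc2)c2ccc(O[Si](C(C)C)(C(C)C)C(C)C)cc2OC1c1ccc(OCc2ccccc2)c(OCc2ccccc2)c1 | intermediate
8 | rac-2-[3,4-bis(benzyloxy)phenyl]-3,3-dimethoxy-7-[(triisopropylsilyl)oxy]chromane (formed in the flask) | COC1(OC)Cc2ccc(O[Si](C(C)C)(C(C)C)C(C)C)cc2OC1c1ccc(OCc2ccccc2)c(OCc2ccccc2)c1 | intermediate
9 | rac-2-[3,4-bis(benzyloxy)phenyl]-7-[(triisopropylsilyl)oxy]chroman-3-one | O=C1Cc2ccc(O[Si](C(C)C)(C(C)C)C(C)C)cc2OC1c1ccc(OCc2ccccc2)c(OCc2ccccc2)c1 | intermediate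
10 | (2R,3R)-2-[3,4-bis(benzyloxy)phenyl]-7-[(triisopropylsilyl)oxy]chroman-3-ol | CC(C)[Si](Oc1ccc2c(c1)O[C@H](c1ccc(OCc3ccccc3)c(OCc3ccccc3)c1)[C@H](O)C2)(C(C)C)C(C)C | intermediate
11 | (2R,3R)-2-[3,4-bis(benzyloxy)phenyl]chromane-3,7-diol | Oc1ccc2c(c1)O[C@H](c1ccc(OCc3ccccc3)c(OCc3ccccc3)c1)[C@H](O)C2 | intermediate
12 | (2R,3R)-6-bromo-2-[3,4-bis(benzyloxy)phenyl]chromane-3,7-diol | Oc1c(Br)cc2c(c1)O[C@H](c1ccc(OCc3ccccc3)c(OCc3ccccc3)c1)[C@H](O)C2 | intermediate
13 | (2R,3R)-6-bromo-2-[3,4-bis(benzyloxy)phenyl]-3-hydroxy-2,3-dihydro-7H-chromen-7-one (para-quinone methide, formed in the flask) | O=C1C(Br)=CC2=C[C@@H](O)[C@@H](c3ccc(OCc4ccccc4)c(OCc4ccccc4)c3)OC2=C1 | intermediate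
14 | (2R,3R,4S)-6-bromo-2-[3,4-bis(benzyloxy)phenyl]-4-(2-ethoxyethoxy)chromane-3,7-diol | Oc1c(Br)cc2c(c1)O[C@H](c1ccc(OCc3ccccc3)c(OCc3ccccc3)c1)[C@H](O)[C@H]2OCCOCC | intermediate
15 | (2R,3S,4S)-6-bromo-2-[3,4-bis(benzyloxy)phenyl]-4-[(2,6-dimethylphenyl)sulfanyl]chromane-3,7-diol | Oc1c(Br)cc2c(c1)O[C@H](c1ccc(OCc3ccccc3)c(OCc3ccccc3)c1)[C@H](O)[C@H]2Sc1c(C)cccc1C | intermediate
16 | (−)-epicatechin, (2R,3R) | Oc1cc(O)c2c(c1)O[C@H](c1ccc(O)c(O)c1)[C@H](O)C2 | starting material
17 | 5,7,3',4'-tetra-O-benzyl-(−)-epicatechin | O(Cc1ccccc1)c1cc(OCc3ccccc3)c2c(c1)O[C@H](c1ccc(OCc3ccccc3)c(OCc3ccccc3)c1)[C@H](O)C2 | intermediate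
18 | 8-bromo-5,7,3',4'-tetra-O-benzyl-(−)-epicatechin | O(Cc1ccccc1)c1cc(OCc3ccccc3)c2c(c1Br)O[C@H](c1ccc(OCc3ccccc3)c(OCc3ccccc3)c1)[C@H](O)C2 | intermediate
19 | 8-bromo-4β-(2-ethoxyethoxy)-5,7,3',4'-tetra-O-benzyl-(−)-epicatechin | O(Cc1ccccc1)c1cc(OCc3ccccc3)c2c(c1Br)O[C@H](c1ccc(OCc3ccccc3)c(OCc3ccccc3)c1)[C@H](O)[C@H]2OCCOCC | intermediate
20 | 8-bromo-5,7,3',4'-tetra-O-benzylepicatechin-(4β→8)-[6-bromo-3',4'-di-O-benzyl-4β-(2,6-dimethylphenylsulfanyl)epifisetinidol] | O(Cc1ccccc1)c1cc(OCc3ccccc3)c2c(c1Br)O[C@H](c1ccc(OCc3ccccc3)c(OCc3ccccc3)c1)[C@H](O)[C@H]2c1c(O)c(Br)cc2c1O[C@H](c1ccc(OCc3ccccc3)c(OCc3ccccc3)c1)[C@H](O)[C@H]2Sc1c(C)cccc1C | intermediate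
21 | (+)-catechin, (2R,3S) | Oc1cc(O)c2c(c1)O[C@H](c1ccc(O)c(O)c1)[C@@H](O)C2 | starting material
22 | 5,7,3',4'-tetra-O-benzyl-(+)-catechin | O(Cc1ccccc1)c1cc(OCc3ccccc3)c2c(c1)O[C@H](c1ccc(OCc3ccccc3)c(OCc3ccccc3)c1)[C@@H](O)C2 | intermediate
23 | 8-bromo-5,7,3',4'-tetra-O-benzylepicatechin-(4β→8)-(6-bromo-3',4'-di-O-benzylepifisetinidol)-(4β→8)-5,7,3',4'-tetra-O-benzylcatechin | O(Cc1ccccc1)c1cc(OCc3ccccc3)c2c(c1Br)O[C@H](c1ccc(OCc3ccccc3)c(OCc3ccccc3)c1)[C@H](O)[C@H]2c1c(O)c(Br)cc2c1O[C@H](c1ccc(OCc3ccccc3)c(OCc3ccccc3)c1)[C@H](O)[C@H]2c1c(OCc3ccccc3)cc(OCc3ccccc3)c2c1O[C@H](c1ccc(OCc3ccccc3)c(OCc3ccccc3)c1)[C@@H](O)C2 | intermediate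
24 | epicatechin-(4β→8)-epifisetinidol-(4β→8)-catechin | Oc1cc(O)c2c(c1)O[C@H](c1ccc(O)c(O)c1)[C@H](O)[C@H]2c1c(O)ccc2c1O[C@H](c1ccc(O)c(O)c1)[C@H](O)[C@H]2c1c(O)cc(O)c2c1O[C@H](c1ccc(O)c(O)c1)[C@@H](O)C2 | target

**Count and risks**

Total steps: 17. Longest linear sequence: 12 steps (steps 1, 3 to 10, 14, 16, 17).

Steps most likely to fail:

Step 5. Alkene 6, or the C3 cation formed when the iodane attacks, may lose H-2 under the sulfonic acid that is set free and aromatise to a 2-arylbenzofuran before the aryl shift; migration of C2 in place of the aryl carbon is a second leak. The fallback sets out from 6 and comes back at 9. OsO4 (cat.) with NMO in acetone–water dihydroxylates the exocyclic alkene under neutral conditions to rac-2-[3,4-bis(benzyloxy)phenyl]-3-(hydroxymethyl)-6-[(triisopropylsilyl)oxy]-2,3-dihydrobenzofuran-3-ol F1. TsCl in pyridine at 0 °C gives the primary mono-tosylate F2. LiClO4 with CaCO3 in THF at 50 °C should then bring about the pinacol-type (semipinacol) rearrangement of the diol monosulfonate, with the same 1,2-aryl shift and ring enlargement but without free acid, to give 9.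

Step 6. Exchange of H-2 may be slower than hydride transfer, or the catalyst may discriminate the ketone faces poorly, so that trans alcohols or material of low enantiomeric purity result. The fallback sets out from 9 and comes back at 10. LiBH(s-Bu)3 with LiBr in THF at −78 °C should reduce the ketone from the face anti to the 2-aryl group to the racemic cis alcohol, that is 10 together with its enantiomer (2S,3S)-2-[3,4-bis(benzyloxy)phenyl]-7-[(triisopropylsilyl)oxy]chroman-3-ol F3. A lipase picked by screening so that F3 is the fast-reacting enantiomer, with vinyl acetate, converts F3 into the (2S,3S) 3-O-acetate F4, and chromatography leaves 10.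

Step 14. The C4 sulfide of 15 may ionise through the para 7-OH under BF3 so that 15 condenses with itself, or attack at the flanked C8 may be too slow and the cation from 19 eliminates. The fallback sets out from 12 and 19 and comes back at 23. Phenol 12, which carries no leaving group at C4, is coupled with 19 (BF3·OEt2, CH2Cl2, −78 to −30 °C) to give 8-bromo-5,7,3',4'-tetra-O-benzylepicatechin-(4β→8)-(6-bromo-3',4'-di-O-benzylepifisetinidol) F5. DDQ with 2-ethoxyethanol then oxidises only the middle-unit C4–H2, which is para to the one free phenol, to the dimer 4β-(2-ethoxyethoxy) ether F6. Me3SiOTf in CH2Cl2 at −78 °C with 22 gives 23.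

Further compounds

F1 | step 5 | rac-2-[3,4-bis(benzyloxy)phenyl]-3-(hydroxymethyl)-6-[(triisopropylsilyl)oxy]-2,3-dihydrobenzofuran-3-ol | OCC1(O)c2ccc(O[Si](C(C)C)(C(C)C)C(C)C)cc2OC1c1ccc(OCc2ccccc2)c(OCc2ccccc2)c1
F2 | step 5 | rac-{2-[3,4-bis(benzyloxy)phenyl]-3-hydroxy-6-[(triisopropylsilyl)oxy]-2,3-dihydrobenzofuran-3-yl}methyl 4-methylbenzenesulfonate | Cc1ccc(cc1)S(=O)(=O)OCC1(O)c2ccc(O[Si](C(C)C)(C(C)C)C(C)C)cc2OC1c1ccc(OCc2ccccc2)c(OCc2ccccc2)c1
F3 | step 6 | (2S,3S)-2-[3,4-bis(benzyloxy)phenyl]-7-[(triisopropylsilyl)oxy]chroman-3-ol | CC(C)[Si](Oc1ccc2c(c1)O[C@@H](c1ccc(OCc3ccccc3)c(OCc3ccccc3)c1)[C@@H](O)C2)(C(C)C)C(C)C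
F4 | step 6 | (2S,3S)-2-[3,4-bis(benzyloxy)phenyl]-7-[(triisopropylsilyl)oxy]chroman-3-yl acetate | CC(C)[Si](Oc1ccc2c(c1)O[C@@H](c1ccc(OCc3ccccc3)c(OCc3ccccc3)c1)[C@@H](OC(C)=O)C2)(C(C)C)C(C)C
F5 | step 14 | 8-bromo-5,7,3',4'-tetra-O-benzylepicatechin-(4β→8)-(6-bromo-3',4'-di-O-benzylepifisetinidol) | O(Cc1ccccc1)c1cc(OCc3ccccc3)c2c(c1Br)O[C@H](c1ccc(OCc3ccccc3)c(OCc3ccccc3)c1)[C@H](O)[C@H]2c1c(O)c(Br)cc2c1O[C@H](c1ccc(OCc3ccccc3)c(OCc3ccccc3)c1)[C@H](O)C2
F6 | step 14 | 8-bromo-5,7,3',4'-tetra-O-benzylepicatechin-(4β→8)-[6-bromo-3',4'-di-O-benzyl-4β-(2-ethoxyethoxy)epifisetinidol] | O(Cc1ccccc1)c1cc(OCc3ccccc3)c2c(c1Br)O[C@H](c1ccc(OCc3ccccc3)c(OCc3ccccc3)c1)[C@H](O)[C@H]2c1c(O)c(Br)cc2c1O[C@H](c1ccc(OCc3ccccc3)c(OCc3ccccc3)c1)[C@H](O)[C@H]2OCCOCC
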